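## Structural features

The target is a flavonol: a 4H-chromen-4-one in which benzo ring A and pyranone ring C share the C4a–C8a bond, C2 carries the 4-hydroxy-3-methoxyphenyl ring B through the C2–C1' bond, and C3 carries a hydroxyl. Ring A is pentasubstituted: O5 is a free hydroxyl hydrogen-bonded to the C4 carbonyl, O7 carries a prenyl (3-methylbut-2-enyl) group, O8 a methyl group, and only C6 bears hydrogen. There is no stereocentre and no configured double bond, so nothing has to be controlled in space. The fragile parts are three. The aryl prenyl ether is cleaved or cyclised by Brønsted and Lewis acids, saturated or cleaved under hydrogenolysis, rearranged on strong heating and attacked by electrophilic oxidants. The 3-hydroxy-4-pyranone enol is oxidised in base under air. The 5,7,8-trioxygenated chromone can be opened and reclosed to the 5,6,7-isomer by strong acid (Wessely–Moser rearrangement). The real difficulty is the regiochemistry of ring A: its four oxygens are of four different kinds, and a classical closure from a 2,6-dihydroxyaryl ketone would have to choose between two ortho hydroxyls (8-methoxy against 6-methoxy product), all within a protecting-group scheme that spares the prenyl ether. The feature used here is that O5 and O8 stand para to each other on ring A while O1 sits on C8a, the carbon between C8 and the acyl-bearing C4a. This is the pattern left when a C5,C8-quinone with the acyl chain on C4a accepts an oxygen nucleophile at its unsubstituted carbon next to the acyl group. The O1–C8a bond can therefore be made last, by conjugate addition of the C2 enol oxygen to that quinone, and the same event leaves O8 as the only unchelated phenol.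

## Logic of the disconnections

16 from 15: the two ester C–O bonds on O3 and O4' are cut. The free 3-hydroxy-4-pyranone and the guaiacol hydroxyl are the most air- and base-sensitive functions and would compete in the methylation of O8. Acetates are chosen because their removal needs neither acid nor hydrogen, so the prenyl ether is safe. The demand on the forward step is a transesterification mild enough to leave everything else alone.

15 from 14: the O8–CH3 bond is cut. O8 starts as a quinone oxygen and, after ring closure, is the only phenol not locked to the C4 carbonyl, so the ring-A oxygens are told apart without any regiochemical choice. The forward step must mono-alkylate a hydroquinone under a weak base without acetate loss or autoxidation.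

14 from 11 (through 13 and 12): the O1–C8a bond is cut. Ring C disappears and ring A becomes a 2,5-dihydroxy-4-alkoxyphenyl ketone with hydrogen where O1 will stand, so the question of which ortho oxygen closes the ring no longer arises. The forward step must oxidise 11 to 12 and then let the enol oxygen add to the carbon next to the acyl group faster than 12 decomposes. Over-oxidation to 13 must be reversible by reduction, and 11 must never meet acid.

11 from 10: the two O–Si bonds are cut. A free hydroquinone cannot pass through the acylation and the oxidation that build the side chain, so it is stored as a bis-silyl ether and released only just before the key step. The demand is an unmasking that causes no acyl migration and uses no strong acid.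

10 from 9: the C–O bond at the central carbon of the diketone is cut. The oxygen that becomes O3 is introduced at the most acidic carbon after the carbon skeleton is complete, which keeps both coupling partners simple. The forward step needs an oxidant that acetoxylates the enol but spares the alkene and the electron-rich rings.

9 from 5 and 8: the C–C bond between the central methylene and the aroyl carbonyl is cut (Claisen disconnection). This splits the molecule into two halves of similar size and makes the route convergent. Because 8 carries an aryl acetate, the forward C-acylation must work without a strong base.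

8 from 7 from 6: the C–Cl bond and then the phenol ester bond are cut; both forward steps are routine functional-group operations on a commercial acid.

5 from 4, 4 from 2 and 3, 2 from 1: the O–Si bonds, then the O7–CH2 bond, then the aryl–acetyl C–C bond are cut. The prenyl group is attached early, on the one phenol that is para to the ketone, and the ketone comes from an O-to-C acetyl shift on commercial 1. The forward demands are a regioselective mono-alkylation of a triol and a Fries reaction carried out before any acid-labile group is present.

## Other disconnections considered

Alternative 1: The cut is the C4a–C5 bond, with ring A assembled from the four carbons of a cyclobutenone and the C5=C6 bond of a preformed pyranone (these two carbons become C4a and C8a). In the forward key step, heating 4-[5-(benzyloxy)-6-(4-benzyloxy-3-methoxyphenyl)-4-oxo-4H-pyran-2-yl]-4-methoxy-3-(propan-2-yloxy)cyclobut-2-en-1-one A1 would open the four-membered ring to a dienylketene. Its ketene carbon would close onto the pyranone carbon that becomes C4a, and tautomerisation would give 3-(benzyloxy)-2-(4-benzyloxy-3-methoxyphenyl)-5-hydroxy-7-isopropoxy-8-methoxychromen-4-one A2.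
- In its favour: every ring-A substituent is placed by the substitution of A1, so there is no regiochemical choice. The 8-methoxy group and the free 5-hydroxyl arrive directly, so no selective methylation is needed; on this point it is better than the chosen plan. Electrocyclic ring opening and closure of aryl- and heteroaryl-cyclobutenones is a known reaction class, so on mechanistic precedent it also stands on firmer ground than step 9.
- Against it here: O7 arrives as an isopropyl ether that must be exchanged for prenyl, and the reagents that cleave it (BCl3 and the like) also attack benzyl ethers. After prenylation the two benzyl groups would have to be removed although hydrogenolysis saturates the prenyl alkene and Lewis acids cleave the prenyl ether. Making A1 requires a pyranone metalated next to its ring oxygen, addition to a squarate-derived dione and O-methylation of a tertiary alkoxide, none of which is short or certain.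
- Comparison: structurally both plans solve the ring-A problem. Alternative 1 is mechanistically safer in its key step, but it is clearly longer and its protecting groups clash with the prenyl ether, whereas the chosen plan carries only acetates and silyl ethers.

Alternative 2: The cut is through C8–C8a and C4a–C5 together, so that ring A is built in one annulation onto ring C. In the forward key step, 3-acetoxy-2-(4-acetoxy-3-methoxyphenyl)-5-bromo-4H-pyran-4-one A3 and 1,4-dimethoxy-1,3-bis(trimethylsilyloxy)buta-1,3-diene A4 would combine in a [4+2] sense. The methoxy-bearing CH terminus of A4 would bond to the pyranone carbon that becomes C8a and the ketene-acetal terminus to the brominated carbon, and loss of HBr and methanol would give 3-acetoxy-2-(4-acetoxy-3-methoxyphenyl)-5,7-dihydroxy-8-methoxychromen-4-one A5.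
- In its favour: two skeletal bonds form in one operation and the route is convergent. A5 already carries the 8-methoxy group and has O7 as its only unchelated phenol, so prenylation would be a known selective alkylation, and the final acetate methanolysis is the same as in the chosen plan. On the end game it is at least the equal of the chosen plan and arguably better, since no hydroquinone has to be handled under base.
- Against it here: the dienophile is the C5=C6 bond of a 4-pyranone, a vinylogous ester with some aromatic stabilisation, which is a poor partner. A4 carries an alkoxy group on its nucleophilic terminus, is hard to prepare as one geometric isomer and is very sensitive to hydrolysis. Regiochemistry rests on electronic bias alone, and the reverse orientation would give the 6-methoxy isomer. Conjugate addition at the unsubstituted pyranone carbon followed by pyranone ring opening is a likely diversion. Both A3 and A4 need syntheses of their own.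
- Comparison: on precedent the two key steps are equal, since neither has been shown on its substrate class. In the chosen plan, however, only one aromatising six-membered closure is geometrically possible, so its regiochemistry is enforced by structure and not by electronics. Step economy would be similar at best.

Alternative 3: The cut is through C4–C4a and O1–C2, joining a ring-A phenol to a three-carbon keto ester that carries ring B. In the forward key step, 5-(benzyloxy)-2-methoxybenzene-1,3-diol A6 and ethyl 2-(benzyloxy)-3-(4-benzyloxy-3-methoxyphenyl)-3-oxopropanoate A7 would be heated together without catalyst. C-acylation by the ester and condensation of a phenol oxygen with the ketone would give 3,5-bis(benzyloxy)-2-(4-benzyloxy-3-methoxyphenyl)-7-hydroxy-8-methoxychromen-4-one A8.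
- In its favour: thermal chromone formation from phenols and β-keto esters is a known reaction type, so on precedent it is better than the chosen plan. A6 is symmetrical, so the ring-A regiochemistry is unambiguous. The 8-methoxy group is in place and O7 is free for prenylation. Rings A and C are assembled in the fewest operations of all four plans, so on step count to the core it is the equal or the better.
- Against it here: the condensation needs temperatures well above 200 °C, at which an α-benzyloxy keto ester and benzyl ethers are at risk. A6 is not a catalogue compound and needs a desymmetrising protection sequence. After prenylation at O7, three benzyl ethers would have to be removed although hydrogenolysis and Lewis acids both destroy the prenyl ether, and thermally robust groups that are also mildly removable are few.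
- Comparison: Alternative 3 is shorter to the tricyclic core and better precedented. It pays with harsh conditions and an unsolved end game, whereas the chosen plan stays at or near room temperature after step 1 and pays instead with redox-sensitive intermediates and an unprecedented closure.

Key step: step 9

Remark: the carbon between the two carbonyl groups of 10, 11 and 12 is enolisable and configurationally labile, so these compounds are racemates and are written without a stereodescriptor. Flavone numbering is used for all ring-A atoms, so the electrophilic quinone carbon is the future C8a.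

## Route

Step 1
Reactants: 1 1,2,4-triacetoxybenzene
Product: 2 1-(2,4,5-trihydroxyphenyl)ethanone
Conditions: BF3·OEt2, AcOH, 90 °C; then H2O, 80 °C
Reagents that add atoms: none
Why: Fries rearrangement: BF3 transfers an acetyl group from oxygen to the ring carbon that is para to one oxygen and ortho to another, the most nucleophilic site of the 1,2,4-trioxygenated ring, and the remaining O-acetyl groups are hydrolysed in the hot aqueous work-up. No prenyl group is present yet, so acid and heat do no harm.

Step 2
Reactants: 2 1-(2,4,5-trihydroxyphenyl)ethanone; 3 prenyl bromide (1-bromo-3-methylbut-2-ene)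
Product: 4 1-[2,5-dihydroxy-4-(3-methylbut-2-enyloxy)phenyl]ethanone
Conditions: 3 (1.05 equiv), NaHCO3 (1.5 equiv), DMF, 40 °C, Ar
Reagents that add atoms: none
Why: Williamson etherification under acidity control: the 4-OH, para to the acetyl group, is the most acidic phenol and the only one that NaHCO3 ionises to a useful extent, whereas the 2-OH is tied up in a hydrogen bond to the carbonyl and the 5-OH is not conjugated with it; this is the selectivity known for catechols that carry a para carbonyl group. Argon protects the hydroxyhydroquinone from autoxidation.

Step 3
Reactants: 4 1-[2,5-dihydroxy-4-(3-methylbut-2-enyloxy)phenyl]ethanone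
Product: 5 1-[2,5-bis(tert-butyldimethylsilyloxy)-4-(3-methylbut-2-enyloxy)phenyl]ethanone
Conditions: TBSCl (2.5 equiv), imidazole (5 equiv), DMF, rt → 40 °C, Ar
Reagents that add atoms: tert-butyldimethylsilyl chloride, CC(C)(C)[Si](C)(C)Cl
Why: Silyl ether formation at both phenols; the chelated 2-OH reacts more slowly, hence the excess of reagent and the mild warming. The two silyl ethers prevent O-acylation in step 6 and phenol oxidation in step 7 and can later be removed by fluoride without acid.

Step 4
Reactants: 6 vanillic acid (4-hydroxy-3-methoxybenzoic acid)
Product: 7 4-acetoxy-3-methoxybenzoic acid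
Conditions: Ac2O, pyridine, rt; then H2O
Reagents that add atoms: acetic anhydride, CC(=O)OC(C)=O
Why: O-Acetylation of the phenol; any mixed anhydride formed at the carboxyl group is hydrolysed in the aqueous work-up. The acetate is chosen because it is the phenol protection whose final removal does not endanger the prenyl ether.

Step 5
Reactants: 7 4-acetoxy-3-methoxybenzoic acid
Product: 8 4-acetoxy-3-methoxybenzoyl chloride
Conditions: (COCl)2, DMF (cat.), CH2Cl2, 0 °C → rt
Reagents that add atoms: oxalyl chloride, O=C(Cl)C(=O)Cl
Why: Acid chloride formation through the chloroiminium salt generated from DMF and oxalyl chloride; the aryl acetate and the methyl ether are inert.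

Step 6
Reactants: 5 1-[2,5-bis(tert-butyldimethylsilyloxy)-4-(3-methylbut-2-enyloxy)phenyl]ethanone; 8 4-acetoxy-3-methoxybenzoyl chloride
Product: 9 1-(4-acetoxy-3-methoxyphenyl)-3-[2,5-bis(tert-butyldimethylsilyloxy)-4-(3-methylbut-2-enyloxy)phenyl]propane-1,3-dione
Conditions: MgBr2·OEt2 (2.5 equiv), iPr2NEt (3 equiv), CH2Cl2, rt; then pH 4 aqueous wash
Reagents that add atoms: none
Why: Crossed Claisen condensation by soft enolisation: coordination of MgBr2 acidifies the methyl ketone so that the tertiary amine can deprotonate it, and the magnesium enolate is C-acylated by 8, the product being held as a chelated magnesium diketonate that resists a second acylation. Because no strong base is present, the aryl acetate of 8 and the silyl ethers of 5 survive.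

Step 7
Reactants: 9 1-(4-acetoxy-3-methoxyphenyl)-3-[2,5-bis(tert-butyldimethylsilyloxy)-4-(3-methylbut-2-enyloxy)phenyl]propane-1,3-dione
Product: 10 rac-2-acetoxy-1-(4-acetoxy-3-methoxyphenyl)-3-[2,5-bis(tert-butyldimethylsilyloxy)-4-(3-methylbut-2-enyloxy)phenyl]propane-1,3-dione
Conditions: PhI(OAc)2 (1.2 equiv), AcOH–CH2Cl2, rt
Reagents that add atoms: (diacetoxyiodo)benzene, CC(=O)OI(OC(C)=O)c1ccccc1
Why: α-Acetoxylation of a 1,3-diketone by a hypervalent iodine diacetate: the enol attacks iodine and an acetate then displaces iodobenzene at the central carbon. Without a strong acid activator the reagent should not attack the trisubstituted alkene or the silyloxy-substituted ring; the new centre forms as a racemate and is labile, which is of no consequence because it becomes sp2 C3.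

Step 8
Reactants: 10 rac-2-acetoxy-1-(4-acetoxy-3-methoxyphenyl)-3-[2,5-bis(tert-butyldimethylsilyloxy)-4-(3-methylbut-2-enyloxy)phenyl]propane-1,3-dione
Product: 11 rac-2-acetoxy-1-(4-acetoxy-3-methoxyphenyl)-3-[2,5-dihydroxy-4-(3-methylbut-2-enyloxy)phenyl]propane-1,3-dione
Conditions: Bu4NF (2.2 equiv), AcOH (3 equiv), THF, 0 °C, Ar; pH 7 buffer work-up; used at once
Reagents that add atoms: none
Why: Fluoride cleavage of the two aryl silyl ethers, buffered with acetic acid so that neither phenoxide nor alkoxide is available for acetate cleavage or acyl migration. Stronger acid is avoided because it would dehydrate the ortho-hydroxyaryl diketone in the classical sense, through the 2-OH, to the isomeric 6-hydroxychromone; 11 is therefore generated only just before use.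

Step 9
Reactants: 11 rac-2-acetoxy-1-(4-acetoxy-3-methoxyphenyl)-3-[2,5-dihydroxy-4-(3-methylbut-2-enyloxy)phenyl]propane-1,3-dione
Product: 14 3-acetoxy-2-(4-acetoxy-3-methoxyphenyl)-5,8-dihydroxy-7-(3-methylbut-2-enyloxy)chromen-4-one, via acylquinone 12 (not isolated), via chromene-4,5,8-trione 13 (not isolated)
Conditions: Ag2O (3 equiv), MgSO4, CH2Cl2, 0 °C → rt, dark, Ar; filter; then aq. Na2S2O4, EtOAc
Reagents that add atoms: none
Why: Proposed new method: Ag2O dehydrogenates the acylhydroquinone to the 2-acyl-1,4-benzoquinone 12, in which the unsubstituted ring carbon next to the acyl group (the future C8a) is β to both the side-chain C4 carbonyl and the ring carbonyl at C5 and is therefore the most electrophilic position. The doubly activated CH(OAc) between the two ketones enolises towards the aroyl group and the enol oxygen adds to C8a in a 6-endo-trig oxa-Michael closure that forms O1–C8a and ring C, after which loss of the C8a hydrogen by tautomerisation restores the aromatic ring as the 5,8-hydroquinone 14. The more electron-rich 14 is expected to be oxidised on by the excess Ag2O, or by exchange with 12, to the chromene-4,5,8-trione 13, which Na2S2O4 returns to 14 in the work-up. The closest known reaction types are the addition of oxygen nucleophiles to 2-acyl-1,4-benzoquinones at the carbon next to the acyl group, the oxidative cyclisation of 2-hydroxyaryl 2,5-dioxygenated-phenyl ketones to xanthones through the aroylquinone, and Nenitzescu-type quinone annulations. No stereocentre is created, and the labile centre of 11 becomes sp2 C3. The selectivity needed is O-attack at C8a and not at a quinone carbonyl or at C6: addition to a carbonyl is reversible and cannot aromatise, C6 is deactivated as the α-carbon of the vinylogous ester formed by the 7-alkoxy group and lies beyond the reach of the three-atom tether, and C-attack by the enol would require a four-membered ring. Oxidation before any contact with acid also removes the ortho hydroxyl whose conventional cyclodehydration would lead to the 6-hydroxy isomer.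

Step 10
Reactants: 14 3-acetoxy-2-(4-acetoxy-3-methoxyphenyl)-5,8-dihydroxy-7-(3-methylbut-2-enyloxy)chromen-4-one
Product: 15 3-acetoxy-2-(4-acetoxy-3-methoxyphenyl)-5-hydroxy-8-methoxy-7-(3-methylbut-2-enyloxy)chromen-4-one
Conditions: MeI (1.2 equiv), K2CO3 (1.2 equiv), acetone, rt, Ar
Reagents that add atoms: iodomethane, CI
Why: Partial O-methylation (Williamson): the 8-OH is a free phenol, whereas the 5-OH is locked in a hydrogen bond to the C4 carbonyl and is far less acidic and nucleophilic, the classical basis for turning 5,8-dihydroxyflavones into 5-hydroxy-8-methoxyflavones. A small excess of anhydrous K2CO3 at room temperature under argon should keep the two acetates in place and the hydroquinone from autoxidation.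

Step 11
Reactants: 15 3-acetoxy-2-(4-acetoxy-3-methoxyphenyl)-5-hydroxy-8-methoxy-7-(3-methylbut-2-enyloxy)chromen-4-one
Product: 16 3,5-dihydroxy-2-(4-hydroxy-3-methoxyphenyl)-8-methoxy-7-(3-methylbut-2-enyloxy)chromen-4-one
Conditions: K2CO3 (0.2 equiv), MeOH, 0 °C → rt, Ar; then AcOH
Reagents that add atoms: none
Why: Base-catalysed transesterification (Zemplén-type methanolysis): catalytic methoxide cleaves the enol acetate on O3 and the aryl acetate on O4', both activated esters, while the ethers, the prenyl alkene and the chelated phenol are untouched. Exclusion of air protects the liberated 3-hydroxy-4-pyranone until the mixture is neutralised.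

## Compound list

1 | 1,2,4-triacetoxybenzene (benzene-1,2,4-triyl triacetate) | CC(=O)Oc1ccc(OC(C)=O)c(OC(C)=O)c1 | starting material
2 | 1-(2,4,5-trihydroxyphenyl)ethanone | CC(=O)c1cc(O)c(O)cc1O | intermediate
3 | prenyl bromide (1-bromo-3-methylbut-2-ene) | CC(C)=CCBr | starting material
4 | 1-[2,5-dihydroxy-4-(3-methylbut-2-enyloxy)phenyl]ethanone | CC(=O)c1cc(O)c(OCC=C(C)C)cc1O | intermediate
5 | 1-[2,5-bis(tert-butyldimethylsilyloxy)-4-(3-methylbut-2-enyloxy)phenyl]ethanone | CC(=O)c1cc(O[Si](C)(C)C(C)(C)C)c(OCC=C(C)C)cc1O[Si](C)(C)C(C)(C)C | intermediate
6 | vanillic acid (4-hydroxy-3-methoxybenzoic acid) | COc1cc(C(=O)O)ccc1O | starting material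
7 | 4-acetoxy-3-methoxybenzoic acid | COc1cc(C(=O)O)ccc1OC(C)=O | intermediate
8 | 4-acetoxy-3-methoxybenzoyl chloride | COc1cc(C(Cl)=O)ccc1OC(C)=O | intermediate
9 | 1-(4-acetoxy-3-methoxyphenyl)-3-[2,5-bis(tert-butyldimethylsilyloxy)-4-(3-methylbut-2-enyloxy)phenyl]propane-1,3-dione | COc1cc(C(=O)CC(=O)c2cc(O[Si](C)(C)C(C)(C)C)c(OCC=C(C)C)cc2O[Si](C)(C)C(C)(C)C)ccc1OC(C)=O | intermediate
10 | rac-2-acetoxy-1-(4-acetoxy-3-methoxyphenyl)-3-[2,5-bis(tert-butyldimethylsilyloxy)-4-(3-methylbut-2-enyloxy)phenyl]propane-1,3-dione (racemic, labile centre) | COc1cc(C(=O)C(OC(C)=O)C(=O)c2cc(O[Si](C)(C)C(C)(C)C)c(OCC=C(C)C)cc2O[Si](C)(C)C(C)(C)C)ccc1OC(C)=O | intermediate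
11 | rac-2-acetoxy-1-(4-acetoxy-3-methoxyphenyl)-3-[2,5-dihydroxy-4-(3-methylbut-2-enyloxy)phenyl]propane-1,3-dione (racemic, labile centre) | CC(=O)OC(C(=O)c1cc(O)c(OCC=C(C)C)cc1O)C(=O)c1ccc(OC(C)=O)c(OC)c1 | intermediate
12 | rac-2-acetoxy-1-(4-acetoxy-3-methoxyphenyl)-3-[4-(3-methylbut-2-enyloxy)-3,6-dioxocyclohexa-1,4-dien-1-yl]propane-1,3-dione (acylquinone, not isolated) | CC(=O)OC(C(=O)C1=CC(=O)C(OCC=C(C)C)=CC1=O)C(=O)c1ccc(OC(C)=O)c(OC)c1 | intermediate
13 | 3-acetoxy-2-(4-acetoxy-3-methoxyphenyl)-7-(3-methylbut-2-enyloxy)chromene-4,5,8-trione (not isolated) | COc1cc(C2=C(OC(C)=O)C(=O)C3=C(O2)C(=O)C(OCC=C(C)C)=CC3=O)ccc1OC(C)=O | intermediate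
14 | 3-acetoxy-2-(4-acetoxy-3-methoxyphenyl)-5,8-dihydroxy-7-(3-methylbut-2-enyloxy)chromen-4-one | COc1cc(-c2oc3c(O)c(OCC=C(C)C)cc(O)c3c(=O)c2OC(C)=O)ccc1OC(C)=O | intermediate
15 | 3-acetoxy-2-(4-acetoxy-3-methoxyphenyl)-5-hydroxy-8-methoxy-7-(3-methylbut-2-enyloxy)chromen-4-one | COc1cc(-c2oc3c(OC)c(OCC=C(C)C)cc(O)c3c(=O)c2OC(C)=O)ccc1OC(C)=O | intermediate
16 | 3,5-dihydroxy-2-(4-hydroxy-3-methoxyphenyl)-8-methoxy-7-(3-methylbut-2-enyloxy)chromen-4-one | COc1cc(-c2oc3c(OC)c(OCC=C(C)C)cc(O)c3c(=O)c2O)ccc1O | target

## Step count and least certain steps

Total step count: 11. Longest linear sequence: 9 steps (1 to 16 through steps 1, 2, 3, 6, 7, 8, 9, 10 and 11); the branch from 6 adds steps 4 and 5.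

Step 9 (key step, the one that carries the new-method label).
- What may go wrong: the acylquinone may be consumed by intermolecular addition or oligomerisation before the enol oxygen closes, because enolisation of the hindered α-acetoxy diketone may be slow. Reversible hemiketal formation in 11 through its ortho hydroxyl may withhold the oxidisable hydroquinone. Acetyl transfer on the basic oxide surface and incomplete reduction of over-oxidised material are further losses.
- Fallback with known reactions only: it sets out from 3 and 8 and comes back at 13. Ring C is closed in the classical way onto a symmetrical ring A, and O8 is introduced afterwards by para-oxidation.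
  - Commercial 2,4,6-trihydroxyacetophenone would be alkylated with 3 (K2CO3, acetone) at its para hydroxyl to give 1-[2,6-dihydroxy-4-(3-methylbut-2-enyloxy)phenyl]ethanone F1.
  - Silylation as in step 3 would give 1-[2,6-bis(tert-butyldimethylsilyloxy)-4-(3-methylbut-2-enyloxy)phenyl]ethanone F2.
  - Soft-enolisation Claisen condensation with 8 as in step 6 would give 1-(4-acetoxy-3-methoxyphenyl)-3-[2,6-bis(tert-butyldimethylsilyloxy)-4-(3-methylbut-2-enyloxy)phenyl]propane-1,3-dione F3.
  - Acetoxylation with PhI(OAc)2 as in step 7 would give rac-2-acetoxy-1-(4-acetoxy-3-methoxyphenyl)-3-[2,6-bis(tert-butyldimethylsilyloxy)-4-(3-methylbut-2-enyloxy)phenyl]propane-1,3-dione F4.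
  - Buffered fluoride desilylation followed by warming in AcOH containing NaOAc would close ring C by cyclodehydration. This is free of regiochemical choice because the two ortho hydroxyls are equivalent, and it would give 3-acetoxy-2-(4-acetoxy-3-methoxyphenyl)-5-hydroxy-7-(3-methylbut-2-enyloxy)chromen-4-one F5.
  - Teuber oxidation with (KSO3)2NO in aqueous acetone buffered with KH2PO4 would then oxidise the phenol at its free para position C8 to the quinone, which is 13; the chelated phenol is expected to react slowly. Reduction with Na2S2O4 as in the second half of step 9 gives 14.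

Step 8.
- What may go wrong: loss or migration of an acetyl group under fluoride, ring closure of the ortho-hydroxyaryl diketone to a hemiketal followed by dehydration in the wrong sense, and uncontrolled autoxidation of the free hydroquinone during work-up.
- Fallback: it sets out from 10 and comes back at 12 without passing through the free hydroquinone. The bis-silyl ether is oxidised directly to the quinone by oxidative desilylation with (C5H5NH)[CrO3Cl] in CH2Cl2, a known way of releasing quinones from hydroquinone bis-silyl ethers. After filtration through a short pad, 12 would be carried through the closure and the Na2S2O4 work-up of step 9. No new compound is involved.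

Step 7.
- What may go wrong: competing oxidation of the trisubstituted alkene or of the electron-rich ring by the iodine reagent, formation of an iodonium ylide at the central carbon instead of acetate transfer, or oxidative cleavage of the diketone.
- Fallback: it sets out from 9 and comes back at 10, and it replaces the electrophilic oxidant by carbene chemistry. Regitz diazo transfer (4-acetamidobenzenesulfonyl azide, Et3N, MeCN) would give 1-(4-acetoxy-3-methoxyphenyl)-3-[2,5-bis(tert-butyldimethylsilyloxy)-4-(3-methylbut-2-enyloxy)phenyl]-2-diazopropane-1,3-dione F6. O–H insertion of the derived rhodium carbenoid into acetic acid (Rh2(OAc)4 cat., AcOH, CH2Cl2, rt) would then give 10.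

Step 2.
- What may go wrong: alkylation at the 5-OH or at two oxygens, C-prenylation of the electron-rich ring, and autoxidation of the hydroxyhydroquinone under base.
- Fallback: it sets out from 2 and comes back at 4, and it replaces direct alkylation by protection and selective unmasking.
  - Peracetylation (Ac2O, pyridine) would give 1-(2,4,5-triacetoxyphenyl)ethanone F7.
  - Selective removal of the acetate para to the ketone, the best phenoxide leaving group (PhSH, imidazole, N-methylpyrrolidone, 0 °C), would give 1-(2,5-diacetoxy-4-hydroxyphenyl)ethanone F8.
  - Mitsunobu etherification with 3-methylbut-2-en-1-ol (PPh3, diisopropyl azodicarboxylate, THF) would give 1-[2,5-diacetoxy-4-(3-methylbut-2-enyloxy)phenyl]ethanone F9.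
  - Methanolysis (K2CO3 cat., MeOH, Ar) would give 4.

## Further compounds

F1 | step 9 | 1-[2,6-dihydroxy-4-(3-methylbut-2-enyloxy)phenyl]ethanone | CC(=O)c1c(O)cc(OCC=C(C)C)cc1O
F2 | step 9 | 1-[2,6-bis(tert-butyldimethylsilyloxy)-4-(3-methylbut-2-enyloxy)phenyl]ethanone | CC(=O)c1c(O[Si](C)(C)C(C)(C)C)cc(OCC=C(C)C)cc1O[Si](C)(C)C(C)(C)C
F3 | step 9 | 1-(4-acetoxy-3-methoxyphenyl)-3-[2,6-bis(tert-butyldimethylsilyloxy)-4-(3-methylbut-2-enyloxy)phenyl]propane-1,3-dione | COc1cc(C(=O)CC(=O)c2c(O[Si](C)(C)C(C)(C)C)cc(OCC=C(C)C)cc2O[Si](C)(C)C(C)(C)C)ccc1OC(C)=O
F4 | step 9 | rac-2-acetoxy-1-(4-acetoxy-3-methoxyphenyl)-3-[2,6-bis(tert-butyldimethylsilyloxy)-4-(3-methylbut-2-enyloxy)phenyl]propane-1,3-dione | COc1cc(C(=O)C(OC(C)=O)C(=O)c2c(O[Si](C)(C)C(C)(C)C)cc(OCC=C(C)C)cc2O[Si](C)(C)C(C)(C)C)ccc1OC(C)=O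
F5 | step 9 | 3-acetoxy-2-(4-acetoxy-3-methoxyphenyl)-5-hydroxy-7-(3-methylbut-2-enyloxy)chromen-4-one | COc1cc(-c2oc3cc(OCC=C(C)C)cc(O)c3c(=O)c2OC(C)=O)ccc1OC(C)=O
F0 | step 8 | none | none
F6 | step 7 | 1-(4-acetoxy-3-methoxyphenyl)-3-[2,5-bis(tert-butyldimethylsilyloxy)-4-(3-methylbut-2-enyloxy)phenyl]-2-diazopropane-1,3-dione | COc1cc(C(=O)C(=[N+]=[N-])C(=O)c2cc(O[Si](C)(C)C(C)(C)C)c(OCC=C(C)C)cc2O[Si](C)(C)C(C)(C)C)ccc1OC(C)=O
F7 | step 2 | 1-(2,4,5-triacetoxyphenyl)ethanone | CC(=O)c1cc(OC(C)=O)c(OC(C)=O)cc1OC(C)=O
F8 | step 2 | 1-(2,5-diacetoxy-4-hydroxyphenyl)ethanone | CC(=O)c1cc(OC(C)=O)c(O)cc1OC(C)=O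
F9 | step 2 | 1-[2,5-diacetoxy-4-(3-methylbut-2-enyloxy)phenyl]ethanone | CC(=O)c1cc(OC(C)=O)c(OCC=C(C)C)cc1OC(C)=O
A1 | alternative 1 | 4-[5-(benzyloxy)-6-(4-benzyloxy-3-methoxyphenyl)-4-oxo-4H-pyran-2-yl]-4-methoxy-3-(propan-2-yloxy)cyclobut-2-en-1-one | CC(C)OC1=CC(=O)C1(OC)c1cc(=O)c(OCc2ccccc2)c(-c2ccc(OCc3ccccc3)c(OC)c2)o1
A2 | alternative 1 | 3-(benzyloxy)-2-(4-benzyloxy-3-methoxyphenyl)-5-hydroxy-7-isopropoxy-8-methoxychromen-4-one | COc1cc(-c2oc3c(OC)c(OC(C)C)cc(O)c3c(=O)c2OCc2ccccc2)ccc1OCc1ccccc1
A3 | alternative 2 | 3-acetoxy-2-(4-acetoxy-3-methoxyphenyl)-5-bromo-4H-pyran-4-one | COc1cc(-c2occ(Br)c(=O)c2OC(C)=O)ccc1OC(C)=O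
A4 | alternative 2 | 1,4-dimethoxy-1,3-bis(trimethylsilyloxy)buta-1,3-diene (double-bond geometry not specified) | COC=C(O[Si](C)(C)C)C=C(OC)O[Si](C)(C)C
A5 | alternative 2 | 3-acetoxy-2-(4-acetoxy-3-methoxyphenyl)-5,7-dihydroxy-8-methoxychromen-4-one | COc1cc(-c2oc3c(OC)c(O)cc(O)c3c(=O)c2OC(C)=O)ccc1OC(C)=O
A6 | alternative 3 | 5-(benzyloxy)-2-methoxybenzene-1,3-diol | COc1c(O)cc(OCc2ccccc2)cc1O
A7 | alternative 3 | ethyl 2-(benzyloxy)-3-(4-benzyloxy-3-methoxyphenyl)-3-oxopropanoate | CCOC(=O)C(OCc1ccccc1)C(=O)c1ccc(OCc2ccccc2)c(OC)c1
A8 | alternative 3 | 3,5-bis(benzyloxy)-2-(4-benzyloxy-3-methoxyphenyl)-7-hydroxy-8-methoxychromen-4-one | COc1cc(-c2oc3c(OC)c(O)cc(OCc4ccccc4)c3c(=O)c2OCc2ccccc2)ccc1OCc1ccccc1
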